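**Retrosynthetic overview**
- Target 10 comes from triester 9 by one global ester reduction; no protecting groups are used.
- 9 is opened at both benzylic C2–O1 bonds (and the C3–CO2Me bonds) to the acyclic bis(2-hydroxystilbene) 6. Furan ring A (carrying the 4-hydroxy-3-methoxyphenyl group) and furan ring B (fused to the arene with the propenyl chain) are closed last, in one operation, in either order; all four stereocentres are set there.
- 6 comes from styrene 4 and aryl iodide 5 by a Heck disconnection of the inner stilbene.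
- 4 comes from aldehyde 3 by methylenation; 3 from 5-iodovanillin 1 and 4-vinylguaiacol 2 (Heck); 5 from 1 (Wittig).

Assumption: the sense of induction of the new step 5 cannot be predicted, so the ligand antipode that gives the (2R) series is fixed by a test reaction (CD and rotation against known trans-dihydrobenzofuran neolignans).

**Step 1**
Reactants: 1 5-iodovanillin (4-hydroxy-3-iodo-5-methoxybenzaldehyde); 2 2-methoxy-4-vinylphenol
Product: 3 4-hydroxy-3-[(E)-2-(4-hydroxy-3-methoxyphenyl)ethenyl]-5-methoxybenzaldehyde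
Conditions: Pd(OAc)2 (3 mol%), Bu4NCl, NaHCO3, DMF, 80 °C, argon
Reagents that add atoms: none
Why: Mizoroki–Heck reaction; the aryl–Pd species adds to the terminal carbon of the styrene and syn β-hydride elimination gives the (E)-stilbene, free phenols and the aldehyde being tolerated under ligand-free phase-transfer conditions; no stereocentre is formed.

**Step 2**
Reactants: 3 4-hydroxy-3-[(E)-2-(4-hydroxy-3-methoxyphenyl)ethenyl]-5-methoxybenzaldehyde
Product: 4 4-ethenyl-2-[(E)-2-(4-hydroxy-3-methoxyphenyl)ethenyl]-6-methoxyphenol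
Conditions: MePPh3Br, KOtBu (4.5 equiv each), THF, 0 °C to rt; aq. NH4Cl
Reagents that add atoms: methyltriphenylphosphonium bromide, C[P+](c1ccccc1)(c1ccccc1)c1ccccc1.[Br-]
Why: Wittig methylenation; two equivalents of ylide deprotonate the phenols and the excess olefinates the phenoxide-deactivated aldehyde, leaving the stilbene untouched; no stereocentre is formed.

**Step 3**
Reactants: 1 5-iodovanillin
Product: 5 methyl (E)-3-(4-hydroxy-3-iodo-5-methoxyphenyl)prop-2-enoate (methyl 5-iodoferulate)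
Conditions: Ph3P=CHCO2Me (1.5 equiv), toluene, 90 °C
Reagents that add atoms: methyl (triphenylphosphoranylidene)acetate, COC(=O)C=P(c1ccccc1)(c1ccccc1)c1ccccc1
Why: Wittig olefination with a stabilised ylide gives the (E)-cinnamate selectively and does not touch the aryl iodide or the phenol; no stereocentre is formed.

**Step 4**
Reactants: 4 4-ethenyl-2-[(E)-2-(4-hydroxy-3-methoxyphenyl)ethenyl]-6-methoxyphenol; 5 methyl (E)-3-(4-hydroxy-3-iodo-5-methoxyphenyl)prop-2-enoate
Product: 6 methyl (E)-3-{4-hydroxy-3-[(E)-2-{4-hydroxy-3-[(E)-2-(4-hydroxy-3-methoxyphenyl)ethenyl]-5-methoxyphenyl}ethenyl]-5-methoxyphenyl}prop-2-enoate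
Conditions: Pd(OAc)2 (5 mol%), Bu4NCl, NaHCO3, BHT (cat.), DMF, 75 °C, argon, dark
Reagents that add atoms: none
Why: Mizoroki–Heck reaction; oxidative addition occurs only at the C–I bond of 5 and insertion only at the single terminal alkene of 4 (the internal stilbene and the cinnamate are inert), giving the second (E)-stilbene; no stereocentre is formed.

**Step 5**
Reactants: 6 methyl (E)-3-{4-hydroxy-3-[(E)-2-{4-hydroxy-3-[(E)-2-(4-hydroxy-3-methoxyphenyl)ethenyl]-5-methoxyphenyl}ethenyl]-5-methoxyphenyl}prop-2-enoate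
Product: 9 methyl (2R,3R)-2-[(2R,3R)-2-(4-hydroxy-3-methoxyphenyl)-7-methoxy-3-(methoxycarbonyl)-2,3-dihydro-1-benzofuran-5-yl]-7-methoxy-5-[(E)-3-methoxy-3-oxoprop-1-enyl]-2,3-dihydro-1-benzofuran-3-carboxylate, via ring A monocyclised diester 7 (not isolated), via ring B monocyclised diester 8 (not isolated)
Conditions: Pd(OCOCF3)2 (10 mol%), Ph-box [2,2'-(propane-2,2-diyl)bis(4-phenyl-4,5-dihydrooxazole)] (12 mol%, enantiomer chosen for the (2R) series), p-benzoquinone (3 equiv), CO (3 bar), MeOH/CH2Cl2 1:5, −20 to 0 °C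
Reagents that add atoms: carbon monoxide, [C-]#[O+]; methanol, CO
Why: Proposed new method: the bis(oxazoline)-bound divalent palladium centre binds one face of each (E)-stilbene C=C bond and the neighbouring phenol oxygen adds from the opposite face to the carbon bearing the para-oxygenated aryl group (5-endo anti-oxypalladation, the ring-closing and enantiodetermining C–O bond formation); the benzylic C–Pd bond then takes up CO with retention faster than β-hydride loss and methanolysis releases the ester, so E geometry plus anti addition gives the 2,3-trans rings, the ligand fixes 2R, and because both rings arise from the same catalyst-controlled event the minor sense of induction ends up mostly in a separable diastereomer; p-benzoquinone returns zerovalent palladium to divalent palladium; the closest known reaction type is the intramolecular Wacker-type alkoxycarbonylation of alkenols and alkenylphenols (5-exo and 6-exo, including enantioselective phenol cyclisation–methoxycarbonylation to chromans), whereas the 5-endo mode on a 1,2-diarylalkene and its twofold use are untested.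

**Step 6**
Reactants: 9 the (2R,3R,2'R,3'R) triester
Product: 10 (E)-3-[(2R,3S)-2-[(2R,3S)-2-(4-hydroxy-3-methoxyphenyl)-3-(hydroxymethyl)-7-methoxy-2,3-dihydro-1-benzofuran-5-yl]-3-(hydroxymethyl)-7-methoxy-2,3-dihydro-1-benzofuran-5-yl]prop-2-en-1-ol (CNP0250921.1)
Conditions: iBu2AlH (DIBAL-H, 10 equiv), THF/toluene, −78 to −30 °C; aq. potassium sodium tartrate
Reagents that add atoms: none
Why: Hydride reduction of three esters with DIBAL-H, 1,2-selective on the cinnamate to give the (E)-allylic alcohol; the non-basic, low-temperature conditions avoid C3 epimerisation and β-aryloxy elimination, so the four stereocentres are untouched (3R becomes 3S only by CIP priority change).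

**Compound list**
1 | 5-iodovanillin (4-hydroxy-3-iodo-5-methoxybenzaldehyde) | COc1cc(C=O)cc(I)c1O | starting material
2 | 2-methoxy-4-vinylphenol | COc1cc(C=C)ccc1O | starting material
3 | 4-hydroxy-3-[(E)-2-(4-hydroxy-3-methoxyphenyl)ethenyl]-5-methoxybenzaldehyde | COc1cc(/C=C/c2cc(C=O)cc(OC)c2O)ccc1O | intermediate
4 | 4-ethenyl-2-[(E)-2-(4-hydroxy-3-methoxyphenyl)ethenyl]-6-methoxyphenol | COc1cc(/C=C/c2cc(C=C)cc(OC)c2O)ccc1O | intermediate
5 | methyl (E)-3-(4-hydroxy-3-iodo-5-methoxyphenyl)prop-2-enoate | COc1cc(/C=C/C(=O)OC)cc(I)c1O | intermediate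
6 | methyl (E)-3-{4-hydroxy-3-[(E)-2-{4-hydroxy-3-[(E)-2-(4-hydroxy-3-methoxyphenyl)ethenyl]-5-methoxyphenyl}ethenyl]-5-methoxyphenyl}prop-2-enoate | COc1cc(/C=C/c2cc(/C=C/c3cc(/C=C/C(=O)OC)cc(OC)c3O)cc(OC)c2O)ccc1O | intermediate
7 | methyl (2R,3R)-2-(4-hydroxy-3-methoxyphenyl)-5-[(E)-2-{2-hydroxy-3-methoxy-5-[(E)-3-methoxy-3-oxoprop-1-enyl]phenyl}ethenyl]-7-methoxy-2,3-dihydro-1-benzofuran-3-carboxylate (ring A closed) | COc1cc([C@@H]2Oc3c(OC)cc(/C=C/c4cc(/C=C/C(=O)OC)cc(OC)c4O)cc3[C@H]2C(=O)OC)ccc1O | intermediate (not isolated)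
8 | methyl (2R,3R)-2-{4-hydroxy-3-[(E)-2-(4-hydroxy-3-methoxyphenyl)ethenyl]-5-methoxyphenyl}-7-methoxy-5-[(E)-3-methoxy-3-oxoprop-1-enyl]-2,3-dihydro-1-benzofuran-3-carboxylate (ring B closed) | COc1cc(/C=C/c2cc([C@@H]3Oc4c(OC)cc(/C=C/C(=O)OC)cc4[C@H]3C(=O)OC)cc(OC)c2O)ccc1O | intermediate (not isolated)
9 | methyl (2R,3R)-2-[(2R,3R)-2-(4-hydroxy-3-methoxyphenyl)-7-methoxy-3-(methoxycarbonyl)-2,3-dihydro-1-benzofuran-5-yl]-7-methoxy-5-[(E)-3-methoxy-3-oxoprop-1-enyl]-2,3-dihydro-1-benzofuran-3-carboxylate | COc1cc([C@@H]2Oc3c(OC)cc([C@@H]4Oc5c(OC)cc(/C=C/C(=O)OC)cc5[C@H]4C(=O)OC)cc3[C@H]2C(=O)OC)ccc1O | intermediate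
10 | (E)-3-[(2R,3S)-2-[(2R,3S)-2-(4-hydroxy-3-methoxyphenyl)-3-(hydroxymethyl)-7-methoxy-2,3-dihydro-1-benzofuran-5-yl]-3-(hydroxymethyl)-7-methoxy-2,3-dihydro-1-benzofuran-5-yl]prop-2-en-1-ol | COc1cc([C@@H]2Oc3c(OC)cc([C@@H]4Oc5c(OC)cc(/C=C/CO)cc5[C@H]4CO)cc3[C@H]2CO)ccc1O | target

**Step count and risks**
Total steps: 6. Longest linear sequence: 5 (steps 1, 2, 4, 5, 6).

The three steps most likely to fail:

Step 5 (the proposed new double oxycarbonylation). It can fail through β-hydride loss to 2-arylbenzofurans, CO insertion into a Pd–OAr bond giving 3-arylcoumarins, methanol addition in place of the phenol, or low enantioselectivity. The fallback uses known chemistry: enantioselective intramolecular benzylic C–H insertion of aryl diazoacetates under a chiral dirhodium carboxylate, which gives cis-2-aryl-2,3-dihydrobenzofuran-3-carboxylates that epimerise to trans with methoxide. It sets out from 1 and 5 and comes back at 9. Bought 4-(tert-butyldimethylsilyloxy)-3-methoxybenzaldehyde (COc1cc(C=O)ccc1O[Si](C)(C)C(C)(C)C) is reduced with NaBH4 in MeOH to [4-(tert-butyldimethylsilyloxy)-3-methoxyphenyl]methanol F1. Mitsunobu etherification of phenol 1 with F1 (PPh3, DIAD, THF) gives 4-{[4-(tert-butyldimethylsilyloxy)-3-methoxyphenyl]methoxy}-3-iodo-5-methoxybenzaldehyde F2, and NaBH4 reduces it to the corresponding benzylic alcohol F3. A second Mitsunobu reaction of F3 with phenol 5 gives the di-iodo bis(benzyl aryl ether) cinnamate F4. Both aryl iodides are coupled with methyl diazoacetate (COC(=O)C=[N+]=[N-]; Pd(PPh3)4, Ag2CO3, Et3N, toluene, rt) to give the bis(aryl diazoacetate) F5. Rh2(S-PTTL)4 (dirhodium tetrakis[N-phthaloyl-(S)-tert-leucinate], or its antipode, whichever gives 2R; toluene, −60 °C) inserts each carbenoid into the neighbouring O–CH2–aryl C–H bond to give the cis,cis-(2R,3S,2'R,3'S) bis(dihydrobenzofuran) silyl ether F6. NaOMe in MeOH epimerises both C3 centres to trans and cleaves the aryl silyl ether, giving 9.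

Step 4 (Heck coupling of the electron-rich, polymerisation-prone vinylphenol 4). It can fail through oligomerisation of 4 or 1,1-diaryl regioisomers. The fallback sets out from 4 and comes back at 6. Cross-metathesis of 4 with vinylboronic acid pinacol ester (C=CB1OC(C)(C)C(C)(C)O1; second-generation Grubbs catalyst, CH2Cl2, 40 °C) gives 2-[(E)-2-(4-hydroxy-3-methoxyphenyl)ethenyl]-6-methoxy-4-[(E)-2-(4,4,5,5-tetramethyl-1,3,2-dioxaborolan-2-yl)ethenyl]phenol F7. Suzuki–Miyaura coupling of F7 with iodide 5 (Pd(dppf)Cl2, K2CO3, dioxane/water, 80 °C) gives 6 with the regiochemistry fixed by the C–B bond.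

Step 2 (Wittig methylenation of an aldehyde deactivated by a para-phenoxide). It can stall at low conversion. The fallback sets out from 3 and comes back at 4. Addition of MeMgBr (4 equiv, THF, 0 °C) gives racemic 4-(1-hydroxyethyl)-2-[(E)-2-(4-hydroxy-3-methoxyphenyl)ethenyl]-6-methoxyphenol F8. Mild dehydration of F8 through the para-quinone methide (pyridinium p-toluenesulfonate cat., BHT, toluene, 80 °C) gives 4.

**Further compounds**
F1 | step 5 | [4-(tert-butyldimethylsilyloxy)-3-methoxyphenyl]methanol | COc1cc(CO)ccc1O[Si](C)(C)C(C)(C)C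
F2 | step 5 | 4-{[4-(tert-butyldimethylsilyloxy)-3-methoxyphenyl]methoxy}-3-iodo-5-methoxybenzaldehyde | COc1cc(COc2c(I)cc(C=O)cc2OC)ccc1O[Si](C)(C)C(C)(C)C
F3 | step 5 | (4-{[4-(tert-butyldimethylsilyloxy)-3-methoxyphenyl]methoxy}-3-iodo-5-methoxyphenyl)methanol | COc1cc(COc2c(I)cc(CO)cc2OC)ccc1O[Si](C)(C)C(C)(C)C
F4 | step 5 | methyl (E)-3-{4-[(4-{[4-(tert-butyldimethylsilyloxy)-3-methoxyphenyl]methoxy}-3-iodo-5-methoxyphenyl)methoxy]-3-iodo-5-methoxyphenyl}prop-2-enoate | COc1cc(COc2c(I)cc(COc3c(I)cc(/C=C/C(=O)OC)cc3OC)cc2OC)ccc1O[Si](C)(C)C(C)(C)C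
F5 | step 5 | bis(aryl diazoacetate): analogue of F4 with each iodine replaced by C(=N2)CO2Me | COc1cc(COc2c(C(=[N+]=[N-])C(=O)OC)cc(COc3c(C(=[N+]=[N-])C(=O)OC)cc(/C=C/C(=O)OC)cc3OC)cc2OC)ccc1O[Si](C)(C)C(C)(C)C
F6 | step 5 | cis,cis-(2R,3S,2'R,3'S) C3-epimer of 9 as its 4-O-tert-butyldimethylsilyl ether | COc1cc([C@@H]2Oc3c(OC)cc([C@@H]4Oc5c(OC)cc(/C=C/C(=O)OC)cc5[C@@H]4C(=O)OC)cc3[C@@H]2C(=O)OC)ccc1O[Si](C)(C)C(C)(C)C
F7 | step 4 | 2-[(E)-2-(4-hydroxy-3-methoxyphenyl)ethenyl]-6-methoxy-4-[(E)-2-(4,4,5,5-tetramethyl-1,3,2-dioxaborolan-2-yl)ethenyl]phenol | COc1cc(/C=C/c2cc(/C=C/B3OC(C)(C)C(C)(C)O3)cc(OC)c2O)ccc1O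
F8 | step 2 | racemic 4-(1-hydroxyethyl)-2-[(E)-2-(4-hydroxy-3-methoxyphenyl)ethenyl]-6-methoxyphenol | COc1cc(/C=C/c2cc(C(C)O)cc(OC)c2O)ccc1O
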